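**Assumptions (one line each)**
- β-Eudesmol (3) is bought as the natural single enantiomer (isolated from essential oils). It supplies C5, C7 and C10.
- The two allyl groups are installed last from aryl bromides, because terminal alkenes would compete in the Co–H step.
- The target is obovatol mono-etherified at the OH meta to the diaryl-ether oxygen.
- In the target SMILES, O is α and CH3 is β at C4. The C4–Me is therefore cis to the C10–Me, and the ether forms on the face anti to the C10 methyl.

## Retrosynthetic overview
1. The target comes from two-fold Pd allylation of dibromide 7.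
2. Dibromide 7 comes from chemoselective (C–I) Cu O-arylation of the less hindered OH of catechol 5.
3. Catechol 5 comes from Dakin oxidation of aldehyde 4, so the CHO is a traceless oxygen surrogate.
4. Aldehyde 4 forms in the key photochemical Markovnikov hydroaryloxylation of β-eudesmol (3) with 5-bromo-2,3-dihydroxybenzaldehyde (2). This sets C4.
5. All carbocycles and the arene ring are pre-formed in commercial materials, so only C–O and C–C(allyl) bonds are made.

## Route

**Step 1**
Reactants: 1 (5-bromo-2-hydroxy-3-methoxybenzaldehyde)
Product: 2 (5-bromo-2,3-dihydroxybenzaldehyde)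
Conditions: BBr3 (2.5 equiv), CH2Cl2, –78 °C → 0 °C, 3 h; MeOH quench
Reagents that add atoms: none
Why: BBr3 cleaves the aryl methyl ether, assisted by chelation to the adjacent OH/CHO (ether cleavage), while ArBr and CHO survive. No stereocenter is involved.

**Step 2**
Reactants: 3 (β-eudesmol), 2 (2 equiv)
Product: 4 (5-bromo-2-hydroxy-3-[(4α-eudesmanyl-11-ol)oxy]benzaldehyde, i.e. the C4 tertiary aryl ether)
Conditions: achiral Co(II)-salen (from 3,5-di-tBu-salicylaldehyde and 2,2-dimethylpropane-1,3-diamine, 5 mol%), Ir[dF(CF3)ppy]2(dtbbpy)PF6 (1 mol%), MeCN, 427 nm blue LEDs, rt, 24 h, degassed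
Reagents that add atoms: none
Why: Proposed new method: an intermolecular, redox-neutral photochemical Co–H MHAT/radical-polar crossover hydroaryloxylation of an unactivated 1,1-disubstituted alkene with a phenol. The mechanism:
- Ir(II) reduces Co(II) to Co(I), and the phenol protonates it to Co(III)–H.
- Co(III)–H transfers H• to C15, giving the tertiary C4 radical. This is captured as Co(III)–alkyl and oxidised by Ir(III)* to a Co(IV)/cation-like species.
- The phenol oxygen traps C4 on the α face, anti to the axial C10 methyl in the rigid trans-decalin. This sets 4α-OAr (substrate control, achiral catalyst).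
- The closest known reactions are Shigehisa-type Co/oxidant hydroalkoxylation and photoredox/Co hydrofunctionalisation.
- Selectivity features: the CHO/Br-deactivated arene resists C-alkylation and photo-oxidation; the CHO-chelated 2-OH is a poor nucleophile, so the free 3-OH reacts; the equatorial 7β-CMe2OH and the 11-OH cannot reach C4.

**Step 3**
Reactants: 4
Product: 5 (5-bromo-3-[(4α-eudesmanyl-11-ol)oxy]benzene-1,2-diol)
Conditions: 30% aq. H2O2 (3 equiv), 2 M NaOH (3 equiv), MeOH, 0 °C → rt, 2 h; Na2S2O4 quench, NH4Cl
Reagents that add atoms: hydrogen peroxide, OO (one O ends up as the new C1–OH)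
Why: Dakin oxidation of an o-hydroxybenzaldehyde converts ArCHO to ArOH via aryl migration and formate hydrolysis. The ether, ArBr and tertiary alcohol are base-stable, and no stereocenter is touched.

**Step 4**
Reactants: 5, 6 (1-bromo-4-iodobenzene, 1.05 equiv)
Product: 7 (diaryl ether dibromide)
Conditions: CuI (10 mol%), picolinic acid (20 mol%), Cs2CO3 (1.2 equiv), DMSO, 70 °C
Reagents that add atoms: none (6 is the aryl source, listed above)
Why: Ullmann-type O-arylation reacts at C–I much faster than at either C–Br. The C1-OH is far less hindered than the C2-OH, which is flanked by the bulky tertiary ether and an OH, so arylation occurs at C1.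

**Step 5**
Reactants: 7, 8 (allyl-Bpin, 2.6 equiv)
Product: 9 (Eudesobovatol A)
Conditions: Pd(dppf)Cl2 (10 mol%), K3PO4 (6 equiv), THF/H2O 10:1, 65 °C, 12 h
Reagents that add atoms: none (8 is the allyl source, listed above)
Why: Suzuki–Miyaura allylation of both ArBr (two-fold) gives the two allyl groups. The free phenol, tertiary alcohol and tertiary aryl ether are untouched, and all stereocenters are unchanged.

## Compound list
1 | 5-bromo-2-hydroxy-3-methoxybenzaldehyde | COc1cc(Br)cc(C=O)c1O | starting material
2 | 5-bromo-2,3-dihydroxybenzaldehyde | O=Cc1cc(Br)cc(O)c1O | intermediate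
3 | β-eudesmol | C=C3CCC[C@]4(C)CC[C@@H](C(C)(C)O)C[C@H]43 | starting material
4 | aryl tertiary ether aldehyde | O=Cc1cc(Br)cc(O[C@]2(C)CCC[C@]3(C)CC[C@@H](C(C)(C)O)C[C@H]32)c1O | intermediate
5 | bromocatechol mono-terpenyl ether | Oc1cc(Br)cc(O[C@]2(C)CCC[C@]3(C)CC[C@@H](C(C)(C)O)C[C@H]32)c1O | intermediate
6 | 1-bromo-4-iodobenzene | Brc1ccc(I)cc1 | starting material
7 | diaryl ether dibromide | Brc1ccc(Oc2cc(Br)cc(O[C@]3(C)CCC[C@]4(C)CC[C@@H](C(C)(C)O)C[C@H]43)c2O)cc1 | intermediate
8 | allyl pinacol boronate | C=CCB1OC(C)(C)C(C)(C)O1 | starting material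
9 | Eudesobovatol A | C=CCc1ccc(Oc2cc(CC=C)cc(O[C@]3(C)CCC[C@]4(C)CC[C@@H](C(C)(C)O)C[C@H]43)c2O)cc1 | target

**Total steps:** 5. **Longest linear sequence:** 5 (1 → 2 → 4 → 5 → 7 → 9).

## Three steps most likely to fail
1. **Step 2 (proposed new step).** Risks are isomerisation of the alkene to α- or γ-eudesmol, low O- versus C-selectivity, and the wrong C4 diastereomer.
   - Fallback (known chemistry): Mukaiyama hydration of 3 (Co(acac)2, PhSiH3, O2) to the 4,11-diol. Then TES-protect the 11-OH, O-arylate the 4-alkoxide with a diaryliodonium salt (Olofsson-type), and continue with the Dakin, Ullmann and Suzuki sequence on the suitably functionalised arene.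
2. **Step 4.** The catechol may oxidise or chelate Cu, and regioselectivity between the C1-OH and C2-OH may be imperfect.
   - Fallback: transition-metal-free mono-O-arylation of the C1 phenoxide with (4-bromophenyl)(mesityl)iodonium triflate (K2CO3, rt).
3. **Step 5.** Allyl-to-propenyl isomerisation or protodebromination may occur.
   - Fallback: Stille allylation with allyltributylstannane (Pd(PPh3)4, LiCl, toluene, 100 °C), which avoids base-promoted isomerisation.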